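In a one-step world, first order in the solid, the percent of solid substrate left at a given time does not depend on the charge. Take that as the zero of the scale and hold the runs against it.

all flasks: gas phase 12 mM (held)
- cedar: solid substrate 0.10 M; run made earlier
- alder: solid substrate 0.15 M; run made earlier
- flask: solid substrate 0.20 M; time 15 d

- cedar (time / d: solid substrate / %, target / %): 0.833: 86.6, 3.3; 2.50: 73.8, 8.1; 4.00: 62.8, 10.6; 6.00: 48.7, 13.8; 10.0: 21.5, 14.4; 12.0: 6.7, 15.7; 15.0: 0, 11.0
- alder (time / d: solid substrate / %, target / %): 0.833: 91.4, 0.7; 2.50: 82.5, 4.0; 4.00: 75.0, 7.6; 6.00: 65.9, 8.6; 10.0: 48.1, 9.9; 12.0: 38.2, 10.0; 15.0: 24.2, 9.5

(each reading ± 0.5 percentage points)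

- why nothing more happens at 15 d, or that something still does (for what has run out or reacted, a solid counts together with what of it has only dissolved) (all of the solid substrate has reacted / it is still moving / forward and back rates have come level)
- part of the solid substrate that has turned into other species by 15 d (what has only dissolved does not count)
- target at 15 d, in percent of the solid substrate charged
- over-reaction product at 15 d, in percent of the solid substrate charged

- solid substrate is a solid; its amount is given per volume of the solution
- at the start none of the gas phase is in solution
- at the start none of the solid substrate is in solution
- what has only dissolved of solid substrate counts as not reacted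
- a reading or a percentage of target counts all its forms, free or not
- the reaction counts as stopped when no species that holds the solid substrate changes by six tenths of a point or more over the second half of the time

At 10.0 d, cedar keeps 21.5% and alder 48.1%, so the percentages part. Turn them into amounts lost:

cedar: 78.5 mM; alder: 77.8 mM

The amounts nearly coincide, so in these two runs the loss reads as pseudo-zero-order in the charge. Take the slope from alder, which keeps solid throughout:

7.00 mM/d

Call this the feed rate, the amount of solid substrate per litre that leaves the solid on each day. Cedar's slope reads 7.06 mM/d. Run alder's line back to the start: it stands at 8.76 mM already lost.

First link, for the flask at 15 d: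

solid lost = (line at start + feed rate × time) / charge = 56.9%

So this reckoning leaves 43.1% solid in the flask, and I take the flask to be still moving. The weak link is the start value: read it as substrate that has only dissolved, which does not count as reacted. Reforged:

reacted = feed rate × time / charge = 52.5%

Alder's target reads 14.7 mM on average over its last three readings; I carry that amount over to the flask, where it is 7.35% of the charge. That leaves an estimated 45 percentage points for what else the reacted solid has become, over-reaction product among it.

The forecast, above this reckoning on conversion, reads: it is still moving, with 53.5% converted, 7.4% target and 46.1% over-reaction product, on the ground that “a saturated or steady solution is feeding the reaction”.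

The flask at 15 d: it is still moving, with 51.5% converted, 7.59% target and 33.9% over-reaction product.

    gas phase ⇌ dissolved gas, rate k1*(csat - [dissolved gas]) (kL = 3.64 /h)
    starting material + dissolved gas → target (k = 1.82 /M/h)
    starting material → side product (k = 0.00501 /h)
    starting material + target ⇌ idle adduct, settled at all times (K = 4.70 /M)
    solid substrate ⇌ starting material, rate k5*(cs5 - [starting material]) while solid is left; crystals form when [starting material] > cs5 (solubility = 15.0 mM, k = 0.0732 /h)
    dissolved gas + target → over-reaction product (k = 1.38 /M/h)

In the flask at 15.0 d, over-reaction product lies below that estimated share, and 9.62% of side product stands beside it. The flask's conversion corresponds to a feed rate of 6.87 mM/d on average. Apply the feed rate to the neighbouring flask, the same charge read at 10 d: the reckoning gives 35.0% converted. That neighbouring flask shows 34.0% converted, with 7.40% target, 6.32% side product and 19.9% over-reaction product.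

The runs were generated by integration with constants of no real substance, and the scatter is random.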